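**Plan**
- Retrosynthesis: the two benzyl ethers and the C3' carbinol (back to a ketone) are removed first. Then the chroman carbon C4' is excised (bonds C4'–C4a' and C3'–C4'), then the bond from the lactone carbon C2 to its benzylic CH2 is cut. Last, the butenolide bonds C2–C3 and O1–C5 are cut, leading back to an arylpyruvate and methyl glyoxylate.
- Enabling feature: the chroman ring (O1', C2' with its two methyl groups, carbinol C3', methylene C4', fusion carbons C4a' and C8a') is the one-carbon homologue of a 2,2-dimethylbenzofuran-3-one. That ketone has no α-hydrogen, and C4' is the extra carbon between the arene and the C3' carbonyl.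
- Forward: the benzofuranone ring (Fries rearrangement, O-alkylation) and the butenolide ring (aldol–lactonisation) are made separately and joined by benzylation at C2. The chroman ring arises last, from the five-membered ring, by one-carbon insertion.
- Stereochemistry: C2 (S) comes from a chiral phase-transfer-catalysed benzylation; C3' (R) comes from a Corey–Bakshi–Shibata reduction of the chroman-3-one.

Key step: step 10

Assumption: the facial sense of the ammonium catalyst in step 9 is assigned by analogy with related ester-stabilised enolates; if the (S)-catalyst should favour the (2R)-product, its enantiomer is used and nothing else changes.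

Numbering used below: furanone O1, C2 (quaternary), C3 (aryl), C4 (OMe), C5 (C=O); chroman positions carry primes.

**Step 1**
Reactants: 1 p-cresol; 2 2-bromo-2-methylpropanoyl bromide
Product: 3 4-methylphenyl 2-bromo-2-methylpropanoate
Conditions: Et3N, CH2Cl2, 0 °C to rt
Reagents that add atoms: none
Why: O-acylation of the phenol by the acid bromide with an amine base (esterification); the tertiary C–Br bond is not touched at this temperature.

**Step 2**
Reactants: 3 4-methylphenyl 2-bromo-2-methylpropanoate
Product: 5 2,2,5-trimethyl-1-benzofuran-3(2H)-one, via o-hydroxyaryl bromoketone 4 (not isolated)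
Conditions: AlCl3 (2.2 equiv), neat, 130 °C; ice/aq HCl; then NaOAc, EtOH, reflux
Reagents that add atoms: none
Why: Fries rearrangement under AlCl3 delivers the acyl group to the free ortho position (para is blocked by the methyl group), and the phenol of 4 then displaces the tertiary α-bromide in a 5-exo-tet O-alkylation, the classical coumaranone closure.

**Step 3**
Reactants: 5 2,2,5-trimethyl-1-benzofuran-3(2H)-one
Product: 6 5-(bromomethyl)-2,2-dimethyl-1-benzofuran-3(2H)-one
Conditions: NBS (1.05 equiv), AIBN (cat.), PhCF3, 80 °C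
Reagents that add atoms: N-bromosuccinimide O=C1CCC(=O)N1Br
Why: Wohl–Ziegler radical bromination; the aryl methyl group carries the only benzylic hydrogens, the ketone has no α-hydrogen, and the non-polar medium suppresses ring bromination.

**Step 4**
Reactants: 7 3,4-bis(benzyloxy)benzaldehyde; 8 imidazolidine-2,4-dione (hydantoin)
Product: 9 (5Z)-5-[3,4-bis(benzyloxy)benzylidene]imidazolidine-2,4-dione
Conditions: NH4OAc, AcOH, reflux
Reagents that add atoms: none
Why: Knoevenagel-type condensation of the acidic C5 methylene of hydantoin with the aldehyde, which should give the thermodynamically preferred (Z)-arylidene compound.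

**Step 5**
Reactants: 9 (5Z)-5-[3,4-bis(benzyloxy)benzylidene]imidazolidine-2,4-dione
Product: 10 3-[3,4-bis(benzyloxy)phenyl]-2-oxopropanoic acid (largely enolised)
Conditions: 20% aq NaOH, N2, reflux; then conc. HCl, 0 °C
Reagents that add atoms: water O
Why: Alkaline hydrolysis of an arylidenehydantoin (the hydantoin route to arylpyruvic acids): the ureide and enamine bonds are cleaved while the aryl benzyl ethers are inert to hydroxide, and nitrogen prevents oxidative cleavage of the enolate.

**Step 6**
Reactants: 10 3-[3,4-bis(benzyloxy)phenyl]-2-oxopropanoic acid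
Product: 11 methyl 3-[3,4-bis(benzyloxy)phenyl]-2-oxopropanoate (largely enolised)
Conditions: MeOH, Me3SiCl (cat.), rt
Reagents that add atoms: methanol CO
Why: Fischer esterification with HCl generated in methanol; the enolised keto group should resist ketal formation at room temperature and the benzyl ethers tolerate dilute anhydrous acid.

**Step 7**
Reactants: 11 methyl 3-[3,4-bis(benzyloxy)phenyl]-2-oxopropanoate; 12 methyl glyoxylate (freshly distilled, 2 equiv)
Product: 13 methyl 3-[3,4-bis(benzyloxy)phenyl]-4-hydroxy-5-oxo-2,5-dihydrofuran-2-carboxylate (racemic)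
Conditions: Et3N (1.1 equiv), THF, 0 °C to rt; 1 M HCl
Reagents that add atoms: none
Why: Cross aldol addition followed by lactonisation (the classical isotetronic acid synthesis): the enolised pyruvate attacks the far more electrophilic aldehyde of 12 through its benzylic carbon, the new alkoxide closes on the pyruvate ester by 5-exo-trig acyl substitution with loss of methanol, and the keto lactone rests as its enol; C2 forms racemic and is set in step 9.

**Step 8**
Reactants: 13 methyl 3-[3,4-bis(benzyloxy)phenyl]-4-hydroxy-5-oxo-2,5-dihydrofuran-2-carboxylate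
Product: 14 methyl 3-[3,4-bis(benzyloxy)phenyl]-4-methoxy-5-oxo-2,5-dihydrofuran-2-carboxylate (racemic)
Conditions: Me3SiCHN2 (2 M in hexanes, 1.2 equiv), toluene/MeOH 4:1, 0 °C
Reagents that add atoms: trimethylsilyldiazomethane C[Si](C)(C)C=[N+]=[N-]
Why: Diazoalkane O-methylation of an acidic enol (methanol-mediated proton transfer, then methyl transfer), which is neutral and therefore leaves the weaker C2–H acid untouched.

**Step 9**
Reactants: 14 methyl 3-[3,4-bis(benzyloxy)phenyl]-4-methoxy-5-oxo-2,5-dihydrofuran-2-carboxylate; 6 5-(bromomethyl)-2,2-dimethyl-1-benzofuran-3(2H)-one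
Product: 15 methyl (2S)-3-[3,4-bis(benzyloxy)phenyl]-2-[(2,2-dimethyl-3-oxo-2,3-dihydro-1-benzofuran-5-yl)methyl]-4-methoxy-5-oxo-2,5-dihydrofuran-2-carboxylate
Conditions: (S)-4,4-dibutyl-2,6-bis(3,4,5-trifluorophenyl)-4,5-dihydro-3H-dinaphtho[2,1-c:1',2'-e]azepinium bromide (2 mol%), Cs2CO3 (solid), toluene, −20 °C
Reagents that add atoms: none
Why: Asymmetric phase-transfer alkylation: carbonate removes the acidic C2–H (flanked by the ester, the lactone oxygen and the vinylogous lactone carbonyl), the planar 2-oxidofuran enolate pairs with the chiral ammonium ion, which shields one face, and the soft benzylic bromide should attack C2 to set the quaternary (S)-centre, as established for α-substituted malonates and phthalide-3-carboxylates; 6 has no enolisable position and is inert to the base.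

**Step 10**
Reactants: 15 methyl (2S)-3-[3,4-bis(benzyloxy)phenyl]-2-[(2,2-dimethyl-3-oxo-2,3-dihydro-1-benzofuran-5-yl)methyl]-4-methoxy-5-oxo-2,5-dihydrofuran-2-carboxylate
Product: 17 methyl (2S)-3-[3,4-bis(benzyloxy)phenyl]-2-[(2,2-dimethyl-3-oxo-3,4-dihydro-2H-chromen-6-yl)methyl]-4-methoxy-5-oxo-2,5-dihydrofuran-2-carboxylate, via C4'-trimethylsilyl chroman-3-one 16 (not isolated)
Conditions: Me3SiCHN2 (1.5 equiv), BF3·OEt2 (2.5 equiv), CH2Cl2, −78 to −20 °C; sat. aq NaHCO3; then 1 M HCl, THF, 0 °C
Reagents that add atoms: trimethylsilyldiazomethane C[Si](C)(C)C=[N+]=[N-]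
Why: Proposed new method: BF3 activates the benzofuranone carbonyl, the diazo carbon adds to it, and loss of N2 from the betaine is accompanied by a 1,2-shift of the aryl carbon C3a (electron-rich, ortho to the ring oxygen) rather than of the quaternary, oxygen-bearing C2, so the inserted carbon becomes the benzylic C4' and the bonds C4'–C4a' and C3'–C4' are formed; the C-silyl ketone 16 is protodesilylated on acidic work-up. The closest known reaction type is the Lewis-acid-promoted diazoalkane ring expansion (Tiffeneau–Demjanov type) of benzo-fused aryl ketones such as 1-indanones and 1-tetralones to 2-tetralones and 2-benzosuberones, which has not been shown on a 2,2-dimethylbenzofuran-3-one. The six-membered chroman ring arises by enlargement of the five-membered ring through this aryl shift, not by an end-to-end cyclisation. No stereocentre is created in the isolated product: the silyl-bearing C4' of 16 is transient and C2 is remote and untouched. The step needs aryl-over-alkyl migration, attack at the ketone rather than at the ester or lactone carbonyls, and a single insertion; these should be secured by the donor-substituted migrating aryl carbon against the hindered, inductively deactivated C(CH3)2–O carbon, by the much higher reactivity of a BF3-bound ketone towards a diazoalkane, and by the silyl group, which holds the product as a β-keto silane until work-up.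

**Step 11**
Reactants: 17 methyl (2S)-3-[3,4-bis(benzyloxy)phenyl]-2-[(2,2-dimethyl-3-oxo-3,4-dihydro-2H-chromen-6-yl)methyl]-4-methoxy-5-oxo-2,5-dihydrofuran-2-carboxylate
Product: 18 methyl (2S)-3-[3,4-bis(benzyloxy)phenyl]-2-{[(3R)-3-hydroxy-2,2-dimethyl-3,4-dihydro-2H-chromen-6-yl]methyl}-4-methoxy-5-oxo-2,5-dihydrofuran-2-carboxylate
Conditions: (S)-1-methyl-3,3-diphenyltetrahydro-1H,3H-pyrrolo[1,2-c][1,3,2]oxazaborole (20 mol%), BH3·SMe2, THF, −30 °C; MeOH
Reagents that add atoms: none
Why: Corey–Bakshi–Shibata reduction: the oxazaborolidine binds borane and the ketone oxygen anti to the larger flank (quaternary C2'), so hydride should reach the face that gives the (3'R)-alcohol (the same sense as acetophenone to (R)-1-phenylethanol with the (S)-catalyst), the remote C2 centre playing no part; esters and the lactone are not reduced at this temperature.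

**Step 12**
Reactants: 18 methyl (2S)-3-[3,4-bis(benzyloxy)phenyl]-2-{[(3R)-3-hydroxy-2,2-dimethyl-3,4-dihydro-2H-chromen-6-yl]methyl}-4-methoxy-5-oxo-2,5-dihydrofuran-2-carboxylate
Product: 19 methyl (2S)-3-(3,4-dihydroxyphenyl)-2-{[(3R)-3-hydroxy-2,2-dimethyl-3,4-dihydro-2H-chromen-6-yl]methyl}-4-methoxy-5-oxo-2,5-dihydrofuran-2-carboxylate
Conditions: H2 (1 atm), 10% Pd/C, EtOAc/MeOH, rt
Reagents that add atoms: none
Why: Catalytic hydrogenolysis of the two aryl benzyl ethers; the tetrasubstituted, electron-poor butenolide alkene and the non-benzylic C–O bonds are not expected to react at balloon pressure, so both stereocentres are untouched.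

**Compound list**
1 | p-cresol (4-methylphenol) | Cc1ccc(O)cc1 | starting material
2 | 2-bromo-2-methylpropanoyl bromide | CC(C)(Br)C(=O)Br | starting material
3 | 4-methylphenyl 2-bromo-2-methylpropanoate | Cc1ccc(OC(=O)C(C)(C)Br)cc1 | intermediate
4 | 2-bromo-1-(2-hydroxy-5-methylphenyl)-2-methylpropan-1-one | Cc1ccc(O)c(C(=O)C(C)(C)Br)c1 | intermediate
5 | 2,2,5-trimethyl-1-benzofuran-3(2H)-one | Cc1ccc2OC(C)(C)C(=O)c2c1 | intermediate
6 | 5-(bromomethyl)-2,2-dimethyl-1-benzofuran-3(2H)-one | BrCc1ccc2OC(C)(C)C(=O)c2c1 | intermediate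
7 | 3,4-bis(benzyloxy)benzaldehyde | O=Cc1ccc(OCc2ccccc2)c(OCc2ccccc2)c1 | starting material
8 | imidazolidine-2,4-dione (hydantoin) | O=C1CNC(=O)N1 | starting material
9 | (5Z)-5-[3,4-bis(benzyloxy)benzylidene]imidazolidine-2,4-dione | O=C1NC(=O)N/C1=C\c2ccc(OCc3ccccc3)c(OCc4ccccc4)c2 | intermediate
10 | 3-[3,4-bis(benzyloxy)phenyl]-2-oxopropanoic acid | OC(=O)C(=O)Cc1ccc(OCc2ccccc2)c(OCc2ccccc2)c1 | intermediate
11 | methyl 3-[3,4-bis(benzyloxy)phenyl]-2-oxopropanoate | COC(=O)C(=O)Cc1ccc(OCc2ccccc2)c(OCc2ccccc2)c1 | intermediate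
12 | methyl glyoxylate (methyl 2-oxoacetate) | COC(=O)C=O | starting material
13 | methyl 3-[3,4-bis(benzyloxy)phenyl]-4-hydroxy-5-oxo-2,5-dihydrofuran-2-carboxylate, racemic | COC(=O)C1OC(=O)C(O)=C1c1ccc(OCc2ccccc2)c(OCc2ccccc2)c1 | intermediate
14 | methyl 3-[3,4-bis(benzyloxy)phenyl]-4-methoxy-5-oxo-2,5-dihydrofuran-2-carboxylate, racemic | COC(=O)C1OC(=O)C(OC)=C1c1ccc(OCc2ccccc2)c(OCc2ccccc2)c1 | intermediate
15 | methyl (2S)-3-[3,4-bis(benzyloxy)phenyl]-2-[(2,2-dimethyl-3-oxo-2,3-dihydro-1-benzofuran-5-yl)methyl]-4-methoxy-5-oxo-2,5-dihydrofuran-2-carboxylate | COC(=O)[C@@]1(Cc2ccc3OC(C)(C)C(=O)c3c2)OC(=O)C(OC)=C1c1ccc(OCc2ccccc2)c(OCc2ccccc2)c1 | intermediate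
16 | methyl (2S)-3-[3,4-bis(benzyloxy)phenyl]-2-{[2,2-dimethyl-3-oxo-4-(trimethylsilyl)-3,4-dihydro-2H-chromen-6-yl]methyl}-4-methoxy-5-oxo-2,5-dihydrofuran-2-carboxylate, both C4' epimers | COC(=O)[C@@]1(Cc2ccc3OC(C)(C)C(=O)C([Si](C)(C)C)c3c2)OC(=O)C(OC)=C1c1ccc(OCc2ccccc2)c(OCc2ccccc2)c1 | intermediate
17 | methyl (2S)-3-[3,4-bis(benzyloxy)phenyl]-2-[(2,2-dimethyl-3-oxo-3,4-dihydro-2H-chromen-6-yl)methyl]-4-methoxy-5-oxo-2,5-dihydrofuran-2-carboxylate | COC(=O)[C@@]1(Cc2ccc3OC(C)(C)C(=O)Cc3c2)OC(=O)C(OC)=C1c1ccc(OCc2ccccc2)c(OCc2ccccc2)c1 | intermediate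
18 | methyl (2S)-3-[3,4-bis(benzyloxy)phenyl]-2-{[(3R)-3-hydroxy-2,2-dimethyl-3,4-dihydro-2H-chromen-6-yl]methyl}-4-methoxy-5-oxo-2,5-dihydrofuran-2-carboxylate | COC(=O)[C@@]1(Cc2ccc3c(c2)C[C@@H](O)C(C)(C)O3)OC(=O)C(OC)=C1c1ccc(OCc2ccccc2)c(OCc2ccccc2)c1 | intermediate
19 | methyl (2S)-3-(3,4-dihydroxyphenyl)-2-{[(3R)-3-hydroxy-2,2-dimethyl-3,4-dihydro-2H-chromen-6-yl]methyl}-4-methoxy-5-oxo-2,5-dihydrofuran-2-carboxylate | COC(=O)[C@@]1(Cc2ccc3c(c2)C[C@@H](O)C(C)(C)O3)OC(=O)C(OC)=C1c1ccc(O)c(O)c1 | target

**Totals**
Total steps: 12. Longest linear sequence: 9 steps (steps 4 to 12, from aldehyde 7); the benzofuranone branch (steps 1 to 3) joins at step 9.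

**Steps most likely to fail**

1. Step 10. The diazoalkane may add too slowly to a ketone that behaves as a vinylogous ester, the quaternary carbon may migrate in part, or the betaine may collapse to a spiro-epoxide. The fallback uses known reactions and forms the same two bonds. Setting out from 15, the ketone is methylenated with Zn/CH2Br2/TiCl4 (Lombardo conditions, which spare esters and lactones) to give methyl (2S)-3-[3,4-bis(benzyloxy)phenyl]-2-[(2,2-dimethyl-3-methylidene-2,3-dihydro-1-benzofuran-5-yl)methyl]-4-methoxy-5-oxo-2,5-dihydrofuran-2-carboxylate F1. Treatment of this exocyclic alkene with PhI(OH)OTs in 95% MeOH should then bring about the hypervalent-iodine oxidative ring enlargement known for exocyclic methylene groups on benzo-fused rings: methanol captures the benzylic cation, the aryl carbon shifts to the iodine-bearing CH2 with loss of PhI, and the ketal is hydrolysed. This comes back to the route at 17.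

2. Step 9. Facial discrimination within the ammonium–enolate ion pair may be insufficient, so that the quaternary centre forms with low enantiomeric purity. The fallback gives up catalyst control for resolution. Setting out from 14 and 6, alkylation with an achiral catalyst (Bu4NBr, solid K2CO3, toluene) gives the racemic benzylation product rac-15 F2. Since it has no salt-forming group, it is resolved by preparative chromatography on a chiral stationary phase (amylose tris(3,5-dimethylphenylcarbamate)); the (2S)-enantiomer re-enters the route as 15.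

3. Step 11. The oxazaborolidine may not distinguish the two carbonyl flanks well enough, or uncatalysed borane reduction may compete, eroding the configuration at C3'; the air-sensitive ketone 17 may also degrade before reduction. The fallback sets C3' by alkene epoxidation instead of ketone reduction. Setting out from 17, NaBH4 in MeOH at −20 °C gives the carbinol as a mixture of C3' epimers F3, for which no control is needed. Dehydration with methyl N-(triethylammoniosulfonyl)carbamate (Burgess reagent, toluene, 80 °C) gives the 2H-chromene F4. Jacobsen epoxidation with (R,R)-[N,N'-bis(3,5-di-tert-butylsalicylidene)-1,2-cyclohexanediaminato]manganese chloride, NaOCl and 4-phenylpyridine N-oxide in CH2Cl2 at 0 °C should give the (3'R,4'R)-epoxide F5. Hydrogenation over Pd/C then cleaves the benzylic C4'–O bond of the epoxide together with the two benzyl ethers, with retention at C3', and comes back to the route at 19.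

**Further compounds**
F1 | step 10 | methyl (2S)-3-[3,4-bis(benzyloxy)phenyl]-2-[(2,2-dimethyl-3-methylidene-2,3-dihydro-1-benzofuran-5-yl)methyl]-4-methoxy-5-oxo-2,5-dihydrofuran-2-carboxylate | COC(=O)[C@@]1(Cc2ccc3OC(C)(C)C(=C)c3c2)OC(=O)C(OC)=C1c1ccc(OCc2ccccc2)c(OCc2ccccc2)c1
F2 | step 9 | racemic methyl 3-[3,4-bis(benzyloxy)phenyl]-2-[(2,2-dimethyl-3-oxo-2,3-dihydro-1-benzofuran-5-yl)methyl]-4-methoxy-5-oxo-2,5-dihydrofuran-2-carboxylate | COC(=O)C1(Cc2ccc3OC(C)(C)C(=O)c3c2)OC(=O)C(OC)=C1c1ccc(OCc2ccccc2)c(OCc2ccccc2)c1
F3 | step 11 | methyl (2S)-3-[3,4-bis(benzyloxy)phenyl]-2-[(3-hydroxy-2,2-dimethyl-3,4-dihydro-2H-chromen-6-yl)methyl]-4-methoxy-5-oxo-2,5-dihydrofuran-2-carboxylate, mixture of C3' epimers | COC(=O)[C@@]1(Cc2ccc3c(c2)CC(O)C(C)(C)O3)OC(=O)C(OC)=C1c1ccc(OCc2ccccc2)c(OCc2ccccc2)c1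
F4 | step 11 | methyl (2S)-3-[3,4-bis(benzyloxy)phenyl]-2-[(2,2-dimethyl-2H-chromen-6-yl)methyl]-4-methoxy-5-oxo-2,5-dihydrofuran-2-carboxylate | COC(=O)[C@@]1(Cc2ccc3c(c2)C=CC(C)(C)O3)OC(=O)C(OC)=C1c1ccc(OCc2ccccc2)c(OCc2ccccc2)c1
F5 | step 11 | (3'R,4'R)-3',4'-epoxide of chromene F4 (cis-fused oxirane on the chroman ring) | COC(=O)[C@@]1(Cc2ccc3c(c2)[C@H]4O[C@H]4C(C)(C)O3)OC(=O)C(OC)=C1c1ccc(OCc2ccccc2)c(OCc2ccccc2)c1
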